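The runs are simulated from invented constants; the scatter is artificial.

Count the charge.

| setting | east | flask |
|---|---|---|
| substrate | 0.020 M | 0.010 M |
| remark | run made earlier |  |
| time |  | 15 d |
east run (percent of the substrate charged)

| time / h | isomer of the product A / % | target / % |
|---|---|---|
| 10.0 | 0.4 | 13.0 |
| 20.0 | 0.6 | 23.7 |
| 25.0 | 2.2 | 26.1 |
| 40.0 | 1.1 | 26.8 |

(scatter of a reading: 0.5 percentage points)
- share of isomer of the product A in isomer of the product A plus target at 2.0 h
- share of isomer of the product A in isomer of the product A plus target at 15 d
- the analysis behind the earlier runs scatters by 0.5 percentage points, standard deviation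

Substrate is the limiting reagent, so I work in fractions of its charge and take these fractions to be unchanged by the smaller charge of this flask. At 40.0 h the east run shows target and isomer of the product A together at 27.9%, which leaves 72.1% unseen. Isomer of the product A reads close to the scatter, so pool its readings over their times. That gives 0.0109 d⁻¹, the fraction of the charge gained per day, the isomer drip.

Against the early climb of target, 0.312 d⁻¹, the drip gives a share of 3.36% at 2.0 h. Run to 15 d, it gives 16.3%, which fits inside the unseen part. With target held at the plateau read in the east run, 26.4%, my share for this flask at 15 d is 38.1%.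

That plateau is the weak link, since the unseen part is larger than target, and target may be only passing through. If target loses half of its plateau, the share reads 55.3%. I commit to the span between these two shares.

The forecast gives 3.5% and 5%, on “parallel formation with a fixed selectivity”. We agree early and differ late.

The flask gives 1.40% and 47.6%.

    substrate → decomposition product (k = 5.71 × 10⁻⁸ s⁻¹)
    intermediate ⇌ target (K = 1.30, k = 4.54 × 10⁻⁵ s⁻¹)
    intermediate ⇌ isomer of the product A (K = 18.8, k = 5.76 × 10⁻⁷ s⁻¹)
    substrate → intermediate (k = 1.36 × 10⁻⁵ s⁻¹)
    target ⇌ isomer of the product B (K = 8.21, k = 1.23 × 10⁻⁵ s⁻¹)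

In this flask target peaks at 26.9% after 1.42 d and stands at 8.97% at 15.0 d. The drip gives 1.63% of isomer of the product A at 1.50 d, where this flask holds 1.74%, but its 16.3% at 15 d is twice the 8.13% standing there.

On the neighbour flask with 0.025 M, the drip again gives 16.3% by 15 d. That computed flask holds 8.13% of isomer of the product A beside 8.97% of target, a share of 47.6%.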